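(Readings and results stem from a simulated flask with made-up constants; scatter was added.)

We have none of the rate constants, so we look for a number that can do without them.

| flask | left-handed substrate | right-handed substrate | partner | free catalyst | added ligand | remark |
|---|---|---|---|---|---|---|
| summer | 0.68 M | 0.68 M | 1 M | 1.4 mM | 1.9 mM | run made earlier |
| dawn | 0.34 M | 0.34 M | 2.04 M | 1.4 mM | 1.9 mM | run made earlier |
| flask | 0.68 M | 0.68 M | 2.04 M | 1.4 mM | 1.9 mM |  |

| run | time / min | left-handed product / % |
|---|---|---|
| summer | 0.500 | 3 |
| summer | 0.833 | 1 |
| summer | 1.33 | 7 |
| summer | 2.00 | 4 |
| summer | 4.00 | 6 |
| summer | 6.00 | 13 |
| dawn | 1.33 | 10 |
| dawn | 2.50 | 17 |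
| dawn | 4.00 | 25 |
| dawn | 5.00 | 29 |
| dawn | 6.00 | 31 |

(scatter of a reading: 2 percentage points)

- free catalyst is single-handed; left-handed substrate and right-handed substrate are mirror images of each other, charged as a racemate, each of them at the stated concentration
- steps that have been proposed: free catalyst + left-handed substrate <-> catalyst intermediate A; free catalyst + right-handed substrate <-> catalyst intermediate B; partner + catalyst intermediate A -> free catalyst + left-handed product; partner + catalyst intermediate B -> free catalyst + right-handed product; left-handed substrate <-> right-handed substrate; free catalyst + added ligand <-> idle complex
- no earlier run changes the charge of free catalyst; that part of a forecast is a guess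

- apparent order in partner when 20% of the left-handed substrate and right-handed substrate together are converted (percent change of the rate of making left-handed product for one percent more partner charged)
- apparent order in free catalyst when 20% of the left-handed substrate and right-handed substrate together are converted (percent change of the rate of making left-handed product for one percent more free catalyst charged)

We take the symmetric case as the zero of our scale: suppose the single-handed catalyst waits bound, in its resting state, shared evenly between the two mirror-image substrates. Then the substrate level drops out of the rate, and the fraction of the charge turned into left-handed product per minute follows the partner equivalents, meaning partner charged per both substrates charged together. This is 0.735 in summer, 3.00 in dawn and 1.50 in the flask.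

To test whether this one number is enough, we divide early slopes by it. Summer's last reading gives 0.0295 /min per equivalent and dawn's first gives 0.0251 /min. Their gap of 0.00440 /min is smaller than the 0.00501 /min that one standard deviation of a dawn reading amounts to, so the pair passes. Dawn's last reading gives 0.0172 /min, less than either, so we hold the number to early conversions. We commit to the mean, 0.0273 /min, and to a partner order of 1. No earlier run changes the catalyst, so our 1 there is a guess.

The forecast gives 0.95 in partner and 1.1 in catalyst, and it reads the runs differently: “the catalyst rests mainly as intermediate B”, where we assumed an even share.

The flask gives 1.1 in partner and 0.97 in catalyst, so the forecast's partner order is low by a factor of 1.16.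

    free catalyst + left-handed substrate ⇌ catalyst intermediate A (K = 3.90 /M, k = 59.0 /M/s)
    free catalyst + right-handed substrate ⇌ catalyst intermediate B (K = 3.30 /M, k = 12.0 /M/s)
    partner + catalyst intermediate A → free catalyst + left-handed product (k = 0.800 /M/s)
    partner + catalyst intermediate B → free catalyst + right-handed product (k = 0.280 /M/s)
    left-handed substrate ⇌ right-handed substrate (k = 0.00240 /s)
    free catalyst + added ligand ⇌ idle complex, settled at all times (K = 170 /M)

After 3.00 min the flask holds 38.4% of its catalyst as catalyst intermediate A and 35.4% as catalyst intermediate B. Our slope and 1.50 put 12.3% left-handed product in the flask by then, and it holds 11.6%. Twice the partner means 3.00 equivalents, so the time to 20% conversion should be multiplied by 0.500, and the run with twice the partner gives a factor of 0.494.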